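The constants are assumed; no experiment stands behind them.

Count this flask in logarithms, with one ratio carried from start to finish.

solid substrate 13 mM; coupling partner 14.3 mM; transfer agent 0.650 mM; initiator 0.91 mM; time 20 h

1. target at 20 h, in percent of the solid substrate charged
2. concentration of starting material in solution at 20 h, in percent of saturation

- in percentages every species weighs as the solid substrate in it: one ended chains counts as two
- for a step with 2 of a species take k times the square, and two of it per event
- as a solid, counted per litre of solution: solid substrate
- at the start none of the solid substrate is in solution
- starting material means what is dissolved; the solid is not counted in it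
- run time (flask): 20 h

    starting material + second chain carrier → released group + first chain carrier (k1 = 2.98 × 10⁶ M⁻¹ h⁻¹)
    solid substrate ⇌ starting material, rate k2*(cs2 - [starting material]) while solid is left; crystals form when [starting material] > cs2 (cs2 = 6.5 mM, k2 = 0.0722 h⁻¹)
    transfer agent + first chain carrier → side product + idle radical (k3 = 33700 M⁻¹ s⁻¹)
    2 idle radical → ended radicals (k4 = 7.6 × 10⁷ M⁻¹ s⁻¹)
    2 first chain carrier → ended chains (k5 = 1.5 × 10⁶ M⁻¹ s⁻¹)
    initiator → 2 initiating radical (k6 = 0.135 h⁻¹)
    starting material + initiating radical → capped initiator + first chain carrier (k7 = 64000 M⁻¹ s⁻¹)
    coupling partner + first chain carrier → target + second chain carrier (k8 = 5.17 × 10⁶ M⁻¹ h⁻¹)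

1. The first chain carrier consumes two reagents: the coupling partner makes target, and the transfer agent makes side product. Both fall against the same carrier, so the logarithms of the fractions left keep a fixed ratio, the selectivity factor 23.5, the constant of the transfer agent's step over that of the coupling partner's step.

2. First way, by supply. Into a solution kept empty the solid delivers 0.469 mM h⁻¹, so in 20 h it gives 9.39 mM, or 72.2% of the charge. If the whole transfer agent charge is consumed, it takes 5.00% as side product, and 67.2% remains as target.

3. Second way, testing that deduction from the rate constants. That much target uses 8.74 mM of coupling partner and leaves 38.9% of its charge. The logarithm of that fraction, multiplied by the selectivity factor, puts the transfer agent 9.64 powers of ten below its charge, so the deduction comes out at 5.00% again. This tests the transfer agent's share, not the supply.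

4. The deduction must also be paid in carriers. The initiator yields 1.70 mM of radicals by then, against 0.650 mM of transfer agent, so this count leaves 1.05 mM of carriers, with losses of carriers to each other not counted. This reckoning commits to the target and stops short of saturation.

5. The forecast gives 67% (63% to 70%) and 0.0023% of saturation (0.0018% to 0.003%). Its ground: “Dissolution is the bottleneck”. Its target stands level with the reckoning above.

6. The flask gives 67.0% of target and 0% of saturation as rounded, both forecast numbers right within the tolerance. Side product in the flask reads 5.00% at 20.0 h. At 10.0 h the coupling partner in the flask reads 71.8% of its charge; the selectivity factor turns that into 0.0416% of transfer agent, and the reading is 0.0417%.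

7. The neighbour flask with 0.23 mM of initiator yields 0.429 mM of radicals; if each radical ends on one transfer agent, the reckoning leaves 34.0% of the transfer agent. Dividing that logarithm by the selectivity factor leaves 95.5% of the coupling partner, or 4.94% of target. That neighbour flask gives 4.94% of target, with 34% of transfer agent left.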